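The constants were chosen freely; the result is computed.

At late times a flask like this has stopped moving, so you start there and ask what can still be standing. You have two flasks, dusk and summer, with the same charges and different times.

- dusk: first end groups 31 mM; second end groups 29.4 mM; time 2.5 min
- summer: first end groups 31 mM; second end groups 29.4 mM; time 8.0 min

    first end groups + second end groups ⇌ links (K1 = 31 M⁻¹, k1 = 5.0 M⁻¹ s⁻¹)
    first end groups + second end groups → rings, rate k2*[first end groups] as long as [second end groups] is above zero (k2 = 0.092 s⁻¹)

- which of these there is most of at the end, counted by the first end groups in it, dusk (links / first end groups / rings)
- which of these there is most of at the end, counted by the first end groups in it, summer (links / first end groups / rings)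
- final amount of the leader among these, as a percentage of the first end groups charged, in dusk
- final amount of the leader among these, as a percentage of the first end groups charged, in summer

Set up a small table with two rows, one per round of reckoning, and in each row write a guess and what it gives.

In row one, you guess that every second end group ends in a ring. Second end groups are the limiting reagent, because c(second end groups) at 29.4 mM is lower than c(first end groups) at 31 mM. That gives the ring ceiling, the charge of second end groups over the charge of first end groups, 94.8 %, and leaves 1.60 mM of first end groups. With links ignored, ring closure takes c(first end groups) down to that rest in 0.537 min, shorter than the 2.5 min of dusk.

In row two, you put that rest back into the link step. The ratio of links to free second end groups at balance is then K1 times the rest, 0.0496, well below one, and a link lasts 0.103 min on average, shorter than the time of dusk. So reading down the table, row two leaves the ceiling of row one standing, and I commit to rings at 94.8 % in both flasks.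

The forecast says rings at 94.8 % for dusk and rings at 94.8 % for summer, holding that “the links, which are reversible with a lifetime of about 6 s, fall apart and feed their second end groups into rings as well”.

The flask gives rings at 94.8 % in dusk and rings at 94.8 % in summer, which is the ring ceiling. In dusk the slowest mode at the asked time has a half-life of 0.0716 min, shorter than the 2.5 min allowed. In summer second end groups are under a fiftieth of their charge by 0.602 min, earlier than its 8.0 min. One change of charge that parts from the forecast's figures is a neighbour of dusk with 12 mM of second end groups, less than dusk holds: it has a ring ceiling of 38.7 %, and it ends with 38.7 % rings and first end groups leading at 61 %.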